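**Retrosynthetic overview**
1. Target 20 is a 3-methylisoquinoline and a salicylaldehyde ring joined by a 2,9-dioxabicyclo[3.3.1]nonane. A 1,3-dioxine ring (on C6–C7 of the isoquinoline) and an isochroman ring (on the benzaldehyde ring) share the bridging oxygen. The acetyl group is carried as vinyl (Tsuji–Wacker, step 11) and the phenol as OTIPS.
2. Key disconnection (step 10): the bond from the acetal CH to the benzaldehyde-ring carbon and both acetal C–O bonds are cut. This leads back to the open-chain (1R,2S)-diol 14 and HC(OMe)3.
3. Enabling feature: the acetal carbon carries the isoquinoline C6 oxygen and the benzylic oxygen of the C7–CH group. This 1,3-related salicyl-alcohol pair can tie an orthoformate carbon into a cyclic dioxocarbenium ion. Its third partner is the arene carbon ortho to OMe and para to the phenol oxygen, the nucleophilic site of a resorcinol-type ring held three atoms away.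
4. Diol 14 comes from an anti-selective asymmetric allylboration of isoquinoline aldehyde 11 with the allylborane made from aryl allene 5. Both 5 and 11 come from bromide 4, which is made from 4-bromo-2,6-dimethoxybenzaldehyde 1.
5. Ring order: pyridine ring of the isoquinoline (step 6), then the 1,3-dioxine ring, then the isochroman ring (both in step 10, the isochroman ring last).

Key step: step 10

Assumption: the SMILES is read as R at the acetal carbon, R at the benzylic O–CH carbon and S at the acetyl-bearing carbon, which places the acetyl group cis to the isoquinoline on the isochroman ring and corresponds to an anti arrangement in the open-chain precursor; 1 and the named reagents are taken as purchasable, and (+)-Ipc2BH is made from (−)-α-pinene and BH3·SMe2.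

**Step 1**
Reactants: 1 4-bromo-2,6-dimethoxybenzaldehyde
Product: 2 4-bromo-2-hydroxy-6-methoxybenzaldehyde
Conditions: BCl3 (1.1 equiv), CH2Cl2, −78 → 0 °C; H2O
Reagents that add atoms: none
Why: Chelation-directed Lewis acid ether cleavage, in which BCl3 binds the formyl oxygen and removes one of the two equivalent ortho methyl groups while the resulting boron chelate resists a second cleavage.

**Step 2**
Reactants: 2 4-bromo-2-hydroxy-6-methoxybenzaldehyde
Product: 3 4-bromo-2-methoxy-6-(triisopropylsilyloxy)benzaldehyde
Conditions: TIPSOTf, 2,6-lutidine, CH2Cl2, 0 °C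
Reagents that add atoms: triisopropylsilyl triflate, CC(C)[Si](OS(=O)(=O)C(F)(F)F)(C(C)C)C(C)C
Why: Standard silylation of a hindered, hydrogen-bonded phenol with a silyl triflate, which installs the bulky non-coordinating group that later steers steps 5 and 10.

**Step 3**
Reactants: 3 4-bromo-2-methoxy-6-(triisopropylsilyloxy)benzaldehyde
Product: 4 2-[4-bromo-2-methoxy-6-(triisopropylsilyloxy)phenyl]-1,3-dioxolane
Conditions: (TMSOCH2)2, TMSOTf (5 mol %), CH2Cl2, −78 → −20 °C; pyridine
Reagents that add atoms: 1,2-bis(trimethylsilyloxy)ethane, C[Si](C)(C)OCCO[Si](C)(C)C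
Why: Noyori acetalisation under water-free kinetic conditions, driven by formation of the disiloxane, masks the formyl group against amide base and allylborane and keeps the ring electron-rich for step 10.

**Step 4**
Reactants: 4 2-[4-bromo-2-methoxy-6-(triisopropylsilyloxy)phenyl]-1,3-dioxolane
Product: 5 2-[2-methoxy-4-(propa-1,2-dien-1-yl)-6-(triisopropylsilyloxy)phenyl]-1,3-dioxolane
Conditions: allenyl-SnBu3, Pd(PPh3)4 (5 mol %), DMF, 80 °C
Reagents that add atoms: tributyl(propa-1,2-dien-1-yl)stannane, C=C=C[Sn](CCCC)(CCCC)CCCC
Why: Stille coupling of an allenylstannane with an aryl bromide, a reaction type known to give the aryl allene rather than the propargyl isomer under neutral conditions that spare acetal and silyl ether.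

**Step 5**
Reactants: 4 2-[4-bromo-2-methoxy-6-(triisopropylsilyloxy)phenyl]-1,3-dioxolane
Product: 7 6-bromo-3-(1,3-dioxolan-2-yl)-2-methoxy-4-(triisopropylsilyloxy)benzaldehyde, via aryllithium 6 (not isolated)
Conditions: LDA (1.2 equiv), THF, −78 °C; DMF, −78 °C; AcOH
Reagents that add atoms: N,N-dimethylformamide, CN(C)C=O
Why: Deprotonative ortho-lithiation of a 3-bromoanisole-type arene at the C–H flanked by OMe and Br (acidified by both, lithium held by OMe) followed by formylation, while the other C–H next to bromine is shielded by the non-coordinating OTIPS group.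

**Step 6**
Reactants: 7 6-bromo-3-(1,3-dioxolan-2-yl)-2-methoxy-4-(triisopropylsilyloxy)benzaldehyde
Product: 9 7-(1,3-dioxolan-2-yl)-8-methoxy-3-methyl-6-(triisopropylsilyloxy)isoquinoline, via alkynyl aldehyde 8 (not isolated)
Conditions: propyne, PdCl2(PPh3)2 (5 mol %), CuI (10 mol %), Et3N, DMF, 50 °C (sealed); then NH4OAc (5 equiv), 80 °C
Reagents that add atoms: propyne, CC#C; ammonium acetate, CC(=O)[O-].[NH4+]
Why: Sonogashira coupling at the formyl-activated C–Br bond followed in the same flask by imination with ammonia and copper-assisted 6-endo-dig attack of nitrogen on the alkyne, the known one-pot coupling–imination–annulation route to isoquinolines, which closes the pyridine ring with the methyl group at C3.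

**Step 7**
Reactants: 9 7-(1,3-dioxolan-2-yl)-8-methoxy-3-methyl-6-(triisopropylsilyloxy)isoquinoline
Product: 10 6-hydroxy-8-methoxy-3-methylisoquinoline-7-carbaldehyde
Conditions: 48% aq HF, MeCN, 0 → 23 °C; neutralise to pH 7
Reagents that add atoms: water, O
Why: Aqueous HF cleaves the aryl silyl ether and hydrolyses the very acid-labile 2,6-dioxygenated aryl dioxolane in one global deprotection.

**Step 8**
Reactants: 10 6-hydroxy-8-methoxy-3-methylisoquinoline-7-carbaldehyde
Product: 11 8-methoxy-3-methyl-6-(triethylsilyloxy)isoquinoline-7-carbaldehyde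
Conditions: TESCl, imidazole, CH2Cl2, 0 °C
Reagents that add atoms: chlorotriethylsilane, CC[Si](Cl)(CC)CC
Why: Routine phenol silylation that removes the acidic O–H before the allylborane is added, with TES chosen because it should fall off in the mildly basic perborate work-up of step 9 while the hindered aryl TIPS ether stays.

**Step 9**
Reactants: 5 2-[2-methoxy-4-(propa-1,2-dien-1-yl)-6-(triisopropylsilyloxy)phenyl]-1,3-dioxolane; 11 8-methoxy-3-methyl-6-(triethylsilyloxy)isoquinoline-7-carbaldehyde
Product: 14 (1R,2S)-2-[4-(1,3-dioxolan-2-yl)-3-methoxy-5-(triisopropylsilyloxy)phenyl]-1-(6-hydroxy-8-methoxy-3-methylisoquinolin-7-yl)but-3-en-1-ol, via allylborane 12 (not isolated), via borinate 13 (not isolated)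
Conditions: (+)-Ipc2BH, THF, 0 → 23 °C; 11, −78 → −20 °C; NaBO3·4H2O, THF/H2O, 23 °C
Reagents that add atoms: none
Why: Allene hydroboration followed by Brown asymmetric allylboration, in which boron adds to the terminal CH2, 1,3-borotropic equilibration gives the conjugated (E)-γ-aryl allylborane, the closed Zimmerman–Traxler chair translates the E geometry into the anti pair, and the isopinocampheyl groups derived from (−)-α-pinene direct attack to the Re face of the aldehyde to set the R carbinol and the S aryl-bearing carbon.

**Step 10**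
Reactants: 14 (1R,2S)-2-[4-(1,3-dioxolan-2-yl)-3-methoxy-5-(triisopropylsilyloxy)phenyl]-1-(6-hydroxy-8-methoxy-3-methylisoquinolin-7-yl)but-3-en-1-ol
Product: 18 vinyl tetracycle aldehyde (TIPS ether; acetal C R; O–CH R; vinyl-bearing C S), via cyclic orthoformate 15 (not isolated), via dioxinylium ion 16 (not isolated), via dioxolane tetracycle 17 (not isolated)
Conditions: HC(OMe)3 (1.5 equiv), TfOH (1.3 equiv), 4 Å MS, CH2Cl2, −20 → 0 °C; then 1 M aq HCl, THF, 0 °C
Reagents that add atoms: trimethyl orthoformate, COC(OC)OC; water, O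
Why: Proposed new method: acid-catalysed exchange of the orthoformate with the C6 phenol and the benzylic alcohol of 14 closes the 1,3-dioxine ring first (6-exo-trig attack of the second oxygen on an acyclic dialkoxycarbenium ion) to give 15, loss of methanol gives the cyclic dioxocarbenium ion 16, and the dialkoxyarene attacks its carbon in a 6-endo-trig Friedel–Crafts step that closes the isochroman ring last and gives 17 after rearomatisation. The closest known reaction types are the oxa-Pictet–Spengler cyclisation, the orthoformate formylation of electron-rich arenes and arylacetones, and the intramolecular Friedel–Crafts capture of cyclic oxocarbenium ions that gives oxygen-bridged benzo-fused bicycles, and what is new is the use of a cyclic orthoformate-derived cation, so that one C1 reagent supplies the acetal carbon and both rings form in one flask. The new acetal stereocentre is controlled by the benzylic C–O stereocentre, because allylic strain with the C8 methoxy group holds the side chain pseudo-axial on the flat cation, the arene can reach only that face and a one-oxygen bridge can only span cis, which gives the R centre, while the two centres set in step 9 are not touched since nothing is enolisable at the vinyl stage. Site selectivity between the two free arene carbons ortho to the side chain is needed: both have one ortho and one para oxygen donor, but the carbon next to OTIPS is shielded by the silyl group, which the neighbouring dioxolane pushes towards it, so attack should occur at the carbon next to the small OMe group. Chemoselectivity is also needed: the dioxolane keeps the ring electron-rich where a free formyl group would deactivate it, the monosubstituted alkene is a far weaker nucleophile than the dialkoxyarene so that Prins closure and 2-oxonia-Cope rearrangement should not compete for a stabilised dioxocarbenium ion, and protonation of the isoquinoline nitrogen disfavours ionisation of the benzylic C–O bond. The aqueous acid quench should hydrolyse only the very labile 2,6-dioxygenated aryl dioxolane, since the bridged acetal, if opened, can only re-close.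

**Step 11**
Reactants: 18 vinyl tetracycle aldehyde (TIPS ether)
Product: 19 acetyl tetracycle aldehyde (TIPS ether; acetal C R; O–CH R; acetyl-bearing C S)
Conditions: PdCl2 (20 mol %), CuCl (50 mol %), O2 (1 atm), DMF/H2O 7:1, 23 °C
Reagents that add atoms: water, O
Why: Tsuji–Wacker oxidation, in which Markovnikov hydroxypalladation of the terminal alkene gives the methyl ketone under weakly acidic conditions that should leave the adjacent, now enolisable stereocentre and the acetal untouched.

**Step 12**
Reactants: 19 acetyl tetracycle aldehyde (TIPS ether)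
Product: 20 CNP0584953.1
Conditions: HF·pyridine, pyridine, THF, 0 °C; pH 7 buffer
Reagents that add atoms: none
Why: Fluoride cleavage of the ortho-formyl aryl silyl ether in an acidic buffer, chosen because base could open the β-alkoxy ketone by E1cB elimination and so erase all three stereocentres.

**Compound list**
1 | 4-bromo-2,6-dimethoxybenzaldehyde | COc1cc(Br)cc(OC)c1C=O | starting material
2 | 4-bromo-2-hydroxy-6-methoxybenzaldehyde | COc1cc(Br)cc(O)c1C=O | intermediate
3 | 4-bromo-2-methoxy-6-(triisopropylsilyloxy)benzaldehyde | COc1cc(Br)cc(O[Si](C(C)C)(C(C)C)C(C)C)c1C=O | intermediate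
4 | 2-[4-bromo-2-methoxy-6-(triisopropylsilyloxy)phenyl]-1,3-dioxolane | COc1cc(Br)cc(O[Si](C(C)C)(C(C)C)C(C)C)c1C1OCCO1 | intermediate
5 | 2-[2-methoxy-4-(propa-1,2-dien-1-yl)-6-(triisopropylsilyloxy)phenyl]-1,3-dioxolane | COc1cc(C=C=C)cc(O[Si](C(C)C)(C(C)C)C(C)C)c1C1OCCO1 | intermediate
6 | [6-bromo-3-(1,3-dioxolan-2-yl)-2-methoxy-4-(triisopropylsilyloxy)phenyl]lithium | COc1c([Li])c(Br)cc(O[Si](C(C)C)(C(C)C)C(C)C)c1C1OCCO1 | intermediate
7 | 6-bromo-3-(1,3-dioxolan-2-yl)-2-methoxy-4-(triisopropylsilyloxy)benzaldehyde | COc1c(C=O)c(Br)cc(O[Si](C(C)C)(C(C)C)C(C)C)c1C1OCCO1 | intermediate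
8 | 3-(1,3-dioxolan-2-yl)-2-methoxy-6-(prop-1-yn-1-yl)-4-(triisopropylsilyloxy)benzaldehyde | COc1c(C=O)c(C#CC)cc(O[Si](C(C)C)(C(C)C)C(C)C)c1C1OCCO1 | intermediate
9 | 7-(1,3-dioxolan-2-yl)-8-methoxy-3-methyl-6-(triisopropylsilyloxy)isoquinoline | COc1c(C2OCCO2)c(O[Si](C(C)C)(C(C)C)C(C)C)cc2cc(C)ncc12 | intermediate
10 | 6-hydroxy-8-methoxy-3-methylisoquinoline-7-carbaldehyde | COc1c(C=O)c(O)cc2cc(C)ncc12 | intermediate
11 | 8-methoxy-3-methyl-6-(triethylsilyloxy)isoquinoline-7-carbaldehyde | COc1c(C=O)c(O[Si](CC)(CC)CC)cc2cc(C)ncc12 | intermediate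
12 | {(E)-3-[4-(1,3-dioxolan-2-yl)-3-methoxy-5-(triisopropylsilyloxy)phenyl]prop-2-en-1-yl}bis(isopinocampheyl)borane, Ipc from (−)-α-pinene | COc1cc(/C=C/CB([C@H]2C[C@H]3C[C@@H]([C@@H]2C)C3(C)C)[C@H]2C[C@H]3C[C@@H]([C@@H]2C)C3(C)C)cc(O[Si](C(C)C)(C(C)C)C(C)C)c1C1OCCO1 | intermediate
13 | bis(isopinocampheyl)borinate of the (1R,2S) adduct, 6-O-TES ether | CC[Si](CC)(CC)Oc1cc2cc(C)ncc2c(OC)c1[C@H](OB([C@H]1C[C@H]2C[C@@H]([C@@H]1C)C2(C)C)[C@H]1C[C@H]2C[C@@H]([C@@H]1C)C2(C)C)[C@H](c1cc(OC)c(C2OCCO2)c(O[Si](C(C)C)(C(C)C)C(C)C)c1)C=C | intermediate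
14 | (1R,2S)-2-[4-(1,3-dioxolan-2-yl)-3-methoxy-5-(triisopropylsilyloxy)phenyl]-1-(6-hydroxy-8-methoxy-3-methylisoquinolin-7-yl)but-3-en-1-ol | Oc1cc2cc(C)ncc2c(OC)c1[C@H](O)[C@H](c1cc(OC)c(C2OCCO2)c(O[Si](C(C)C)(C(C)C)C(C)C)c1)C=C | intermediate
15 | cyclic orthoformate: 2-methoxy-1,3-dioxine ring fused to C6–C7 of the isoquinoline (O1 on C6, C4 the former carbinol carbon, R), C4 bearing the (S)-1-arylallyl group, both epimers at C2 | COC1Oc2cc3cc(C)ncc3c(OC)c2[C@H](O1)[C@H](c1cc(OC)c(C2OCCO2)c(O[Si](C(C)C)(C(C)C)C(C)C)c1)C=C | intermediate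
16 | 1,3-dioxin-2-ylium ion derived from 15 by loss of methoxide | [CH+]1Oc2cc3cc(C)ncc3c(OC)c2[C@H](O1)[C@H](c1cc(OC)c(C2OCCO2)c(O[Si](C(C)C)(C(C)C)C(C)C)c1)C=C | intermediate
17 | bridged tetracycle (isoquinoline-fused 1,3-dioxine and benzo-fused isochroman sharing the bridging O; acetal C R, O–CH R, vinyl-bearing C S); benzo ring from the acetal carbon: OMe, 1,3-dioxolan-2-yl, OTIPS, H | COc1c(C2OCCO2)c(O[Si](C(C)C)(C(C)C)C(C)C)cc2c1[C@H]1Oc3cc4cc(C)ncc4c(OC)c3[C@H](O1)[C@H]2C=C | intermediate
18 | as 17 with CHO in place of the dioxolane (vinyl tetracycle aldehyde, TIPS ether) | COc1c(C=O)c(O[Si](C(C)C)(C(C)C)C(C)C)cc2c1[C@H]1Oc3cc4cc(C)ncc4c(OC)c3[C@H](O1)[C@H]2C=C | intermediate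
19 | as 18 with acetyl in place of vinyl (acetyl-bearing C S), TIPS ether of the target | COc1c(C=O)c(O[Si](C(C)C)(C(C)C)C(C)C)cc2c1[C@H]1Oc3cc4cc(C)ncc4c(OC)c3[C@H](O1)[C@H]2C(C)=O | intermediate
20 | CNP0584953.1 | COc1c(C=O)c(O)cc2c1[C@H]1Oc3cc4cc(C)ncc4c(OC)c3[C@H](O1)[C@H]2C(C)=O | target

**Step count and sequence**
Total step count: 12.
Longest linear sequence: 11 steps (1, 2, 3, 5, 6, 7, 8, 9, 10, 11, 12).

**Steps most likely to fail**

1. **Step 10 (Proposed new method).**
   - What may go wrong: attack of the arene through the wrong ortho carbon, capture of the cation by the vinyl group, or loss of the benzylic oxygen by ionisation before the C–C bond forms.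
   - Fallback (known chemistry), from 7 back to 18: compound 7 already carries the future acetal carbon at the correct ring position.
   - Acetalisation of 7 as in step 3 would give the bis(dioxolane) bromide F1.
   - Stille coupling as in step 4 would give the bis(dioxolane) allene F2.
   - Hydroboration with (+)-Ipc2BH as in step 9 would give the bis(dioxolane) allylborane F3. Its addition to 11 and perborate work-up would give the (1R,2S) bis(dioxolane) diol F4.
   - Aqueous HCl in THF, followed by azeotropic drying with a trace of acid, would hydrolyse both dioxolanes. The freed ortho formyl group would then condense with the benzylic alcohol and the phenol. This is an intramolecular acetalisation under thermodynamic control, and the regiochemical question does not arise.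

2. **Step 9.**
   - What may go wrong: slow addition to the doubly ortho-substituted aldehyde, which forces a higher temperature and brings poor facial selectivity. Incomplete Z-to-E equilibration of the allylborane would erode the anti selectivity.
   - Fallback, from 5 and 11 back to 14: hydroboration of 5 with dicyclohexylborane would give the less hindered achiral (E)-allyl(dicyclohexyl)borane F5.
   - F5 should add to 11 at low temperature through the same chair. Perborate work-up would then give the anti diol as the racemate, that is 14 together with its enantiomer, the (1S,2R)-diol F6.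
   - Classical resolution at the basic isoquinoline nitrogen follows. Fractional crystallisation with camphor-10-sulfonic acid of the required handedness would give the camphorsulfonate salt of 14 F7, and aqueous NaHCO3 would release the free base 14.

3. **Step 11.**
   - What may go wrong: binding of palladium by the isoquinoline nitrogen, migration of the double bond into conjugation with the arene, or attack of water at the terminal carbon.
   - Fallback, from 18 back to 19: Mukaiyama hydration (Co(acac)2, PhSiH3, O2, then P(OEt)3) adds water in the Markovnikov sense by hydrogen-atom transfer. It would give the secondary alcohol F8 as a mixture at the carbinol carbon.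
   - Dess–Martin oxidation under neutral conditions would then give the ketone 19.

**Further compounds**
F1 | step 10 | 2,2'-[4-bromo-2-methoxy-6-(triisopropylsilyloxy)-1,3-phenylene]bis(1,3-dioxolane) | COc1c(C2OCCO2)c(Br)cc(O[Si](C(C)C)(C(C)C)C(C)C)c1C1OCCO1
F2 | step 10 | 2,2'-[2-methoxy-4-(propa-1,2-dien-1-yl)-6-(triisopropylsilyloxy)-1,3-phenylene]bis(1,3-dioxolane) | COc1c(C2OCCO2)c(C=C=C)cc(O[Si](C(C)C)(C(C)C)C(C)C)c1C1OCCO1
F3 | step 10 | {(E)-3-[2,4-bis(1,3-dioxolan-2-yl)-3-methoxy-5-(triisopropylsilyloxy)phenyl]prop-2-en-1-yl}bis(isopinocampheyl)borane | COc1c(C2OCCO2)c(/C=C/CB([C@H]2C[C@H]3C[C@@H]([C@@H]2C)C3(C)C)[C@H]2C[C@H]3C[C@@H]([C@@H]2C)C3(C)C)cc(O[Si](C(C)C)(C(C)C)C(C)C)c1C1OCCO1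
F4 | step 10 | (1R,2S)-2-[2,4-bis(1,3-dioxolan-2-yl)-3-methoxy-5-(triisopropylsilyloxy)phenyl]-1-(6-hydroxy-8-methoxy-3-methylisoquinolin-7-yl)but-3-en-1-ol | Oc1cc2cc(C)ncc2c(OC)c1[C@H](O)[C@H](c1cc(O[Si](C(C)C)(C(C)C)C(C)C)c(C2OCCO2)c(OC)c1C1OCCO1)C=C
F5 | step 9 | dicyclohexyl{(E)-3-[4-(1,3-dioxolan-2-yl)-3-methoxy-5-(triisopropylsilyloxy)phenyl]prop-2-en-1-yl}borane | COc1cc(/C=C/CB(C2CCCCC2)C2CCCCC2)cc(O[Si](C(C)C)(C(C)C)C(C)C)c1C1OCCO1
F6 | step 9 | (1S,2R)-enantiomer of 14 | Oc1cc2cc(C)ncc2c(OC)c1[C@@H](O)[C@@H](c1cc(OC)c(C2OCCO2)c(O[Si](C(C)C)(C(C)C)C(C)C)c1)C=C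
F7 | step 9 | isoquinolinium camphor-10-sulfonate of 14 (the SMILES omits the stereocentres of the enantiopure anion) | Oc1cc2cc(C)[nH+]cc2c(OC)c1[C@H](O)[C@H](c1cc(OC)c(C2OCCO2)c(O[Si](C(C)C)(C(C)C)C(C)C)c1)C=C.CC1(C2CCC1(C(=O)C2)CS(=O)(=O)[O-])C
F8 | step 11 | 1-hydroxyethyl analogue of 19 (both carbinol epimers) | COc1c(C=O)c(O[Si](C(C)C)(C(C)C)C(C)C)cc2c1[C@H]1Oc3cc4cc(C)ncc4c(OC)c3[C@H](O1)[C@H]2C(C)O
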